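**Remark on the chemistry:** the pyran ring is closed at O1–C8a with the C2–O bond intact, so a 2,3-trans flavan needs the anti (1R,2S) alcohol 17 (anti in the extended ring B–C2–C3–C4 chain); chelation-controlled addition of an aryl Grignard reagent to an α-benzyloxy aldehyde would give the syn (1S,2S) isomer and hence the 2,3-cis flavan, so C2 is set here by chelation-controlled hydride reduction of aryl ketone 16.

## Structural features

Shanciol B is a flavan-3-ol: a benzo ring (ring A) is fused to a dihydropyran ring that carries a 4-hydroxy-3-methoxyphenyl group (ring B) at C2 and a hydroxyl at C3. Ring A bears a methoxy group at C7 and, at C5, a two-carbon chain ending in a 3-hydroxyphenyl group (ring C). The only stereocentres are the adjacent C2 (R) and C3 (S), with aryl and hydroxyl trans. The C2–O1 bond is a benzylic ether para to an oxygen of ring B and can ionise under acid, and the two phenols are easily oxidised; the three hydroxyls are therefore carried as benzyl ethers and released last under neutral hydrogenolysis. The difficulty is twofold: the trans C2/C3 pair must be made in one absolute sense without passing through a C2 cation, and ring A is 1,2,3,5-tetrasubstituted with two different groups (O1 at C8a, the arylethyl chain at C5) on the two carbons that flank C4a. Those two carbons are related by a local mirror plane through C4a and C7, so ring A together with C4 is a 2,6-disubstituted 4-methoxybenzyl unit. The key step exploits this: with bromine on both positions, the C2 hydroxyl closes the pyran ring on either bromide, and the one left over is necessarily at C5. Because that closure leaves the C2–O and C3–O bonds alone, both stereocentres must already be present, anti, in the open-chain precursor.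

## Logic of the disconnections

**23 to 22.** The three O–CH2Ph bonds are cut. All hydroxyls are unmasked in one neutral operation at the very end, so no free phenol or free C3 hydroxyl passes through the organometallic steps. The forward step must cleave two aryl benzyl ethers and one alkyl benzyl ether without hydrogenolysing the cyclic benzylic C2–O1 bond.

**22 to 18 and 21 (from 20, from 19).** The C5–CH2 bond is cut. This removes ring C and its chain as a simple styrene and leaves a single aryl bromide on the flavan core. The forward step is an sp2–sp3 coupling at a bromide ortho to the ring fusion, with an alkylborane that must not undergo β-hydride elimination.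

**18 to 17.** The O1–C8a bond is cut, opening the pyran ring to an acyclic alcohol with a mirror-symmetric 2,6-dibromo-4-methoxybenzyl group. The regiochemical problem of ring A disappears, because either bromide gives the same product and the survivor is the C5 handle. The forward step must use the C2 hydroxyl only, stop after one coupling and leave both stereocentres untouched.

**17 to 16.** The C2–H bond is cut, which reduces the stereochemical problem to one stereocentre (C3). The forward reduction must deliver hydride under control by the neighbouring C3 benzyloxy group to give the anti alcohol.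

**16 to 12 and 15 (from 14, from 13).** The bond between the carbonyl carbon (future C2) and ring B is cut. Ring B arrives as an aryl Grignard reagent and the acyl partner is a stable amide. The forward step must stop at the ketone, must not epimerise C3 and must not disturb the ring A bromides.

**12 to 11, then to 10 (from 9) and 5.** The amide C–N bond is exchanged for the imide, and the C3–C4 bond is cut. C3 is then set by alkylating a chiral glycolate enolate with a benzylic bromide. The forward alkylation needs a reactive electrophile at low temperature and high facial selectivity from the auxiliary.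

**5 to 4, 3, 2 and 1; 9 to 8, 6 and 7.** The benzylic C–Br, C–O and aryl–CHO bonds are cut back to a symmetric arene, and the imide N–acyl bond to auxiliary and acid chloride. The forward lithiation must occur between the two bromines without halogen–lithium exchange.

## Other disconnections considered

**Alternative 1:** Ring A itself is cut at C8a–C4a and C5–C6, leading back to the acyclic dienyl ether ynone A2. Heating A2 would engage the 1-alkoxy-3-silyloxybutadiene on the C2 oxygen with the tethered ynone in an intramolecular Diels–Alder reaction, closing the carbocycle and the pyranone at once to give cyclohexa-1,4-diene A1.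
- In its favour: the substitution pattern of ring A follows from connectivity (the silyloxy group ends at C7 and the side chain arrives with the alkyne at C5), so no bromide handle or late cross-coupling is needed. The key step makes two rings and two C–C bonds, against one ring and one C–O bond in step 10; on these points it is the better plan.
- Equal: both plans carry C2 and C3 into the key step already formed.
- Against it: in A2 the C2 oxygen is β to the C4 ketone and is part of a good leaving group, so base-induced elimination threatens, and C3 sits α to an ynone and can epimerise. After aromatisation A1 would still hold a C4 carbonyl, which allows C2 to epimerise by reversible ring opening. A1 must be dehydrogenated, the silyl ether exchanged for a methyl ether and the C4 carbonyl removed next to the labile C2–O1 bond before debenzylation. In fairness, the chosen plan also passes through one epimerisable α-benzyloxy ketone (16), but that ketone is reduced at once under non-basic conditions.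
- Mechanism and step economy: the cycloaddition is sound, but the electron-rich diene must be generated in the presence of the ynone. At least four operations would follow the key step, against two in the chosen plan, and A2 is no easier to make than 17.

**Alternative 2:** The pyran ring is cut at O1–C2 and C3–C4. Salicyl alcohol A4 would be dehydrated to o-quinone methide A6, which adds as a heterodiene across (E)-alkenylboronate A5. The aryl-bearing carbon bonds to O1, the boron-bearing carbon to C4, and the E geometry is transferred to the trans chroman A3. Oxidation of the C–B bond of A3 with retention and hydrogenolysis of the single benzyl ether would give 23.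
- In its favour: it is the most convergent plan and uses the fewest protecting groups, and on both counts it is better than the chosen plan. The trans relationship comes stereospecifically from the alkene geometry, which is at least equal in reliability to the chelation-controlled reduction of step 9. It has two steps after the key step, the same as the chosen plan.
- Against it: neither A4 nor A5 holds a stereocentre, so the single enantiomer depends entirely on a chiral catalyst controlling the face of an o-quinone methide and alkenylboronate cycloaddition, for which there is no secure basis with this substrate pair. The boron-substituted alkene is a weakly nucleophilic partner, and the free 4-hydroxystyrene unit of A5 can oligomerise with A6. A4 needs the unsymmetrical ring A with differentiated oxygens and the side chain already in place, which costs the steps that the chosen plan saves by symmetry.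
- Comparison: the chosen route is longer, but each stereochemical element is traced to a substrate- or auxiliary-controlled step.

**Alternative 3:** The C3=C4 bond of a flav-3-ene is cut, and before that the O1–C2 bond. Iridium-catalysed allylic substitution of cinnamyl carbonate A10 by phenol A9 ([Ir(cod)Cl]2 with a chiral phosphoramidite) would give the branched ether A8 with C2 set by the ligand. The second-generation Grubbs catalyst would then join the ring A vinyl group to the allyl terminus, closing the pyran ring as chromene A7. Hydroboration and oxidation of A7 anti to the C2 aryl group, then hydrogenolysis, would lead to 23.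
- In its favour: C2 is set catalytically and not by a stoichiometric auxiliary, which is better on atom economy. Ring-closing metathesis to 2H-chromenes is dependable. No carbonyl-bearing, epimerisable intermediate appears, which is better than 16. There are two steps after the key step, equal to the chosen plan.
- Against it: A8 is an allyl aryl ether whose C–O bond is both allylic and benzylic to an electron-rich ring, so ionisation (loss of enantiopurity, drift to the linear isomer) and aromatic Claisen rearrangement to C8 are open pathways. A7 can racemise by reversible ring opening. C3 then rests on one substrate-controlled hydroboration in which regiochemistry and facial selectivity must both be won, whereas the chosen plan fixes C3 first and uses it to direct C2. A9 again needs the unsymmetrical, fully substituted ring A.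
- Comparison: overall length would be similar; the deciding burden is fragment A9.

Key step: step 10

## Route

Step 1
Reactants: 1 3,5-dibromoanisole
Product: 3 2,6-dibromo-4-methoxybenzaldehyde, via 2,6-dibromo-4-methoxyphenyllithium 2 (not isolated)
Conditions: LiN(iPr)2 (LDA), THF, −78 °C; DMF, −78 → 0 °C; 1 M HCl
Reagents that add atoms: N,N-dimethylformamide, CN(C)C=O
Why: Directed ortho-lithiation: the C–H between the two bromines is the most acidic ring position and a lithium amide at −78 °C deprotonates without bromine–lithium exchange; aryllithium 2 is then formylated by DMF to give the symmetric aldehyde.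

Step 2
Reactants: 3 2,6-dibromo-4-methoxybenzaldehyde
Product: 4 (2,6-dibromo-4-methoxyphenyl)methanol
Conditions: NaBH4, MeOH–THF, 0 °C
Reagents that add atoms: none
Why: Borohydride reduction of an aromatic aldehyde; the aryl bromides and the methyl ether are inert.

Step 3
Reactants: 4 (2,6-dibromo-4-methoxyphenyl)methanol
Product: 5 2,6-dibromo-4-methoxybenzyl bromide
Conditions: PBr3, CH2Cl2, 0 °C → rt
Reagents that add atoms: phosphorus tribromide, BrP(Br)Br
Why: Conversion of a benzylic alcohol into the bromide through its phosphite ester, followed by SN2 displacement by bromide; nothing else in the molecule reacts.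

Step 4
Reactants: 6 (R)-4-benzyloxazolidin-2-one; 7 benzyloxyacetyl chloride
Product: 9 (R)-4-benzyl-3-[2-(benzyloxy)acetyl]oxazolidin-2-one, via N-lithio oxazolidinone 8 (not isolated)
Conditions: n-BuLi, THF, −78 °C; then 7, −78 → 0 °C
Reagents that add atoms: none
Why: N-acylation of the lithiated oxazolidinone with an acid chloride, the standard entry to N-glycolyl imides; the auxiliary stereocentre is not involved.

Step 5
Reactants: 9 (R)-4-benzyl-3-[2-(benzyloxy)acetyl]oxazolidin-2-one; 5 2,6-dibromo-4-methoxybenzyl bromide
Product: 11 (R)-4-benzyl-3-[(S)-2-(benzyloxy)-3-(2,6-dibromo-4-methoxyphenyl)propanoyl]oxazolidin-2-one, via sodium (Z)-enolate 10 (not isolated)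
Conditions: NaN(SiMe3)2, THF, −78 °C; then 5, −78 → −40 °C
Reagents that add atoms: none
Why: Auxiliary-controlled glycolate enolate alkylation: deprotonation gives the sodium-chelated (Z)-enolate 10, the C4 benzyl group of the (R)-auxiliary blocks one face, and the benzylic bromide attacks the other, which sets the future C3 as S; a primary benzylic bromide is reactive enough at the temperature at which 10 is stable.

Step 6
Reactants: 11 (R)-4-benzyl-3-[(S)-2-(benzyloxy)-3-(2,6-dibromo-4-methoxyphenyl)propanoyl]oxazolidin-2-one
Product: 12 (S)-2-(benzyloxy)-3-(2,6-dibromo-4-methoxyphenyl)-N-methoxy-N-methylpropanamide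
Conditions: MeNHOMe·HCl, AlMe3, CH2Cl2, 0 °C → rt; 1 M HCl work-up
Reagents that add atoms: N,O-dimethylhydroxylamine hydrochloride, CNOC.Cl
Why: Aluminium amide transamination of the imide (Weinreb amide formation): the amide nitrogen is delivered to the exocyclic carbonyl, helped by coordination of aluminium to the α-benzyloxy oxygen; the auxiliary is released for recovery and the α-stereocentre is not enolised under these Lewis-acidic conditions.

Step 7
Reactants: 13 4-bromo-2-methoxyphenol
Product: 14 1-(benzyloxy)-4-bromo-2-methoxybenzene
Conditions: BnBr, K2CO3, DMF, rt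
Reagents that add atoms: benzyl bromide, BrCc1ccccc1
Why: Williamson ether synthesis on a phenol; the benzyl ether tolerates the Grignard, copper and palladium steps and leaves with the others in the last step.

Step 8
Reactants: 14 1-(benzyloxy)-4-bromo-2-methoxybenzene; 12 (S)-2-(benzyloxy)-3-(2,6-dibromo-4-methoxyphenyl)-N-methoxy-N-methylpropanamide
Product: 16 (S)-2-(benzyloxy)-1-[4-(benzyloxy)-3-methoxyphenyl]-3-(2,6-dibromo-4-methoxyphenyl)propan-1-one, via aryl Grignard reagent 15 (not isolated)
Conditions: 14, Mg, THF, reflux; then 12, THF, 0 °C; 1 M HCl, 0 °C
Reagents that add atoms: none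
Why: Weinreb ketone synthesis: the aryl Grignard reagent adds once because this class of amide releases the ketone only on aqueous work-up; an aryl Grignard reagent does not exchange with the ring A bromides at 0 °C and the α-stereocentre is left alone.

Step 9
Reactants: 16 (S)-2-(benzyloxy)-1-[4-(benzyloxy)-3-methoxyphenyl]-3-(2,6-dibromo-4-methoxyphenyl)propan-1-one
Product: 17 (1R,2S)-2-(benzyloxy)-1-[4-(benzyloxy)-3-methoxyphenyl]-3-(2,6-dibromo-4-methoxyphenyl)propan-1-ol
Conditions: Zn(BH4)2, Et2O, −40 → 0 °C; aq. NH4Cl
Reagents that add atoms: none
Why: Chelation-controlled ketone reduction: divalent zinc bridges the carbonyl oxygen and the α-benzyloxy oxygen, and hydride enters on the side of the α-hydrogen, away from the ring A benzyl group; this gives the anti (1R,2S) alcohol, so the new C2 stereocentre is controlled by C3.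

Step 10
Reactants: 17 (1R,2S)-2-(benzyloxy)-1-[4-(benzyloxy)-3-methoxyphenyl]-3-(2,6-dibromo-4-methoxyphenyl)propan-1-ol
Product: 18 (2R,3S)-3-(benzyloxy)-2-[4-(benzyloxy)-3-methoxyphenyl]-5-bromo-7-methoxychromane
Conditions: CuI (10 mol %), 3,4,7,8-tetramethyl-1,10-phenanthroline (20 mol %), Cs2CO3, toluene (0.05 M), 110 °C, Ar
Reagents that add atoms: none
Why: Cs2CO3 deprotonates the C2 hydroxyl at phenanthroline-ligated monovalent copper, the copper alkoxide adds oxidatively to one ortho C–Br bond (a trivalent copper aryl alkoxide) and C–O reductive elimination forms O1–C8a and returns monovalent copper. The closest known reaction type is the Ullmann-type copper-catalysed intramolecular O-arylation of secondary alcohols with aryl bromides that gives chromans. The pyran ring (O1, C2, C3, C4, C4a, C8a) is closed in a 6-exo mode at an aromatic carbon. No stereocentre is created; the C2–O and C3–O bonds are not broken, so the anti arrangement of 17 becomes the 2,3-trans arrangement of 18. Site selectivity is not needed, because the two bromides exchange by rotation about the aryl–CH2 bond and lead to the same product. Ring-size selectivity is secured by the benzyl ether on the C3 oxygen, which leaves the C2 hydroxyl as the only nucleophile. Monocoupling is secured because the second bromide has no intramolecular partner and intermolecular etherification is slow at this dilution, so it remains as the C5 handle. Copper is chosen over palladium because its alkoxides are less prone to β-hydride elimination, the pathway that would oxidise the benzylic alcohol back to 16.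

Step 11
Reactants: 19 3-(benzyloxy)benzaldehyde
Product: 20 1-(benzyloxy)-3-vinylbenzene
Conditions: Ph3PCH3Br, KOtBu, THF, 0 °C → rt
Reagents that add atoms: methyltriphenylphosphonium bromide, C[P+](c1ccccc1)(c1ccccc1)c1ccccc1.[Br-]
Why: Wittig methylenation of an aromatic aldehyde with the non-stabilised ylide; the benzyl ether is inert.

Step 12
Reactants: 18 (2R,3S)-3-(benzyloxy)-2-[4-(benzyloxy)-3-methoxyphenyl]-5-bromo-7-methoxychromane; 20 1-(benzyloxy)-3-vinylbenzene
Product: 22 (2R,3S)-3-(benzyloxy)-2-[4-(benzyloxy)-3-methoxyphenyl]-5-{2-[3-(benzyloxy)phenyl]ethyl}-7-methoxychromane, via B-alkyl-9-BBN borane 21 (not isolated)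
Conditions: 20, 9-BBN-H, THF, 0 °C → rt; then 18, PdCl2(dppf) (5 mol %), aq. K3PO4, THF–DMF, 65 °C
Reagents that add atoms: none
Why: Anti-Markovnikov hydroboration of the styrene puts boron on the terminal carbon (21); B-alkyl Suzuki–Miyaura coupling then joins this primary alkyl group to C5 by oxidative addition of zerovalent palladium into the only C–Br bond, base-assisted transmetalation and reductive elimination, which the wide-bite-angle dppf ligand favours over β-hydride elimination.

Step 13
Reactants: 22 (2R,3S)-3-(benzyloxy)-2-[4-(benzyloxy)-3-methoxyphenyl]-5-{2-[3-(benzyloxy)phenyl]ethyl}-7-methoxychromane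
Product: 23 shanciol B, (2R,3S)-5-[2-(3-hydroxyphenyl)ethyl]-2-(4-hydroxy-3-methoxyphenyl)-7-methoxychroman-3-ol
Conditions: H2 (1 atm), Pd(OH)2/C, EtOAc–MeOH, rt
Reagents that add atoms: none
Why: Catalytic hydrogenolysis of the two aryl benzyl ethers and the secondary alkyl benzyl ether under neutral conditions; the cyclic benzylic C2–O1 ether is expected to survive, as is general for benzyl-protected flavan-3-ols, and neither stereocentre is affected.

## Compound list

1 | 3,5-dibromoanisole | COc1cc(Br)cc(Br)c1 | starting material
2 | 2,6-dibromo-4-methoxyphenyllithium (not isolated) | COc1cc(Br)c([Li])c(Br)c1 | intermediate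
3 | 2,6-dibromo-4-methoxybenzaldehyde | COc1cc(Br)c(C=O)c(Br)c1 | intermediate
4 | (2,6-dibromo-4-methoxyphenyl)methanol | COc1cc(Br)c(CO)c(Br)c1 | intermediate
5 | 2,6-dibromo-4-methoxybenzyl bromide | COc1cc(Br)c(CBr)c(Br)c1 | intermediate
6 | (R)-4-benzyloxazolidin-2-one | O=C1N[C@H](Cc2ccccc2)CO1 | starting material
7 | benzyloxyacetyl chloride | O=C(Cl)COCc1ccccc1 | starting material
8 | N-lithio derivative of (R)-4-benzyloxazolidin-2-one (not isolated) | [Li]N1[C@H](Cc2ccccc2)COC1=O | intermediate
9 | (R)-4-benzyl-3-[2-(benzyloxy)acetyl]oxazolidin-2-one | O=C(COCc1ccccc1)N1[C@H](Cc2ccccc2)COC1=O | intermediate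
10 | sodium (Z)-enolate of 9 (not isolated) | [Na+].[O-]/C(=C\OCc1ccccc1)N1[C@H](Cc2ccccc2)COC1=O | intermediate
11 | (R)-4-benzyl-3-[(S)-2-(benzyloxy)-3-(2,6-dibromo-4-methoxyphenyl)propanoyl]oxazolidin-2-one | COc1cc(Br)c(C[C@H](OCc2ccccc2)C(=O)N2[C@H](Cc3ccccc3)COC2=O)c(Br)c1 | intermediate
12 | (S)-2-(benzyloxy)-3-(2,6-dibromo-4-methoxyphenyl)-N-methoxy-N-methylpropanamide | COc1cc(Br)c(C[C@H](OCc2ccccc2)C(=O)N(C)OC)c(Br)c1 | intermediate
13 | 4-bromo-2-methoxyphenol | COc1cc(Br)ccc1O | starting material
14 | 1-(benzyloxy)-4-bromo-2-methoxybenzene | COc1cc(Br)ccc1OCc1ccccc1 | intermediate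
15 | [4-(benzyloxy)-3-methoxyphenyl]magnesium bromide (not isolated) | COc1cc([Mg]Br)ccc1OCc1ccccc1 | intermediate
16 | (S)-2-(benzyloxy)-1-[4-(benzyloxy)-3-methoxyphenyl]-3-(2,6-dibromo-4-methoxyphenyl)propan-1-one | COc1cc(Br)c(C[C@H](OCc2ccccc2)C(=O)c2ccc(OCc3ccccc3)c(OC)c2)c(Br)c1 | intermediate
17 | (1R,2S)-2-(benzyloxy)-1-[4-(benzyloxy)-3-methoxyphenyl]-3-(2,6-dibromo-4-methoxyphenyl)propan-1-ol | O[C@H](c1ccc(OCc2ccccc2)c(OC)c1)[C@@H](OCc1ccccc1)Cc1c(Br)cc(OC)cc1Br | intermediate
18 | (2R,3S)-3-(benzyloxy)-2-[4-(benzyloxy)-3-methoxyphenyl]-5-bromo-7-methoxychromane | COc1cc(Br)c2c(c1)O[C@H](c1ccc(OCc3ccccc3)c(OC)c1)[C@@H](OCc1ccccc1)C2 | intermediate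
19 | 3-(benzyloxy)benzaldehyde | O=Cc1cccc(OCc2ccccc2)c1 | starting material
20 | 1-(benzyloxy)-3-vinylbenzene | C=Cc1cccc(OCc2ccccc2)c1 | intermediate
21 | 9-{2-[3-(benzyloxy)phenyl]ethyl}-9-borabicyclo[3.3.1]nonane (not isolated) | C(Cc1cccc(OCc2ccccc2)c1)B1C2CCCC1CCC2 | intermediate
22 | (2R,3S)-3-(benzyloxy)-2-[4-(benzyloxy)-3-methoxyphenyl]-5-{2-[3-(benzyloxy)phenyl]ethyl}-7-methoxychromane | COc1cc(CCc3cccc(OCc4ccccc4)c3)c2c(c1)O[C@H](c1ccc(OCc3ccccc3)c(OC)c1)[C@@H](OCc1ccccc1)C2 | intermediate
23 | shanciol B, (2R,3S)-5-[2-(3-hydroxyphenyl)ethyl]-2-(4-hydroxy-3-methoxyphenyl)-7-methoxychroman-3-ol | COc1cc(CCc2cccc(O)c2)c2c(c1)O[C@H](c1ccc(O)c(OC)c1)[C@@H](O)C2 | target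

## Step count and least certain steps

Total: 13 steps. Longest linear sequence: 10 steps (steps 1, 2, 3, 5, 6, 8, 9, 10, 12, 13, from 1 to 23).

**Step 10 (key step).**
- What may go wrong: β-hydride elimination from the metal-bound benzylic alkoxide would oxidise the alcohol to the ketone and hydrodebrominate ring A. Oxidative addition at an electron-rich, ortho-substituted C–Br bond may be slow, which gives intermolecular etherification time to compete.
- Fallback: from 17 back to 18, by elimination–addition through an aryne instead of metal catalysis. LiN(iPr)2 (2.2 equiv, THF, −78 °C) would deprotonate the hydroxyl and one ring A C–H lying between a bromine and the methoxy group. On warming towards 0 °C, loss of lithium bromide would give the aryne lithium alkoxide F1. Its alkoxide adds to the aryne carbon that carried the bromine, which is the six-membered closure and also the electronically favoured site, being meta to the methoxy group. Protonation on work-up gives 18 with the other bromine untouched. The base must be held near two equivalents, because 18 still has a C–H next to bromine.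

**Step 5.**
- What may go wrong: SN2 displacement at the benzylic carbon flanked by two ortho bromines may be slow at the temperature where enolate 10 is stable, so that decomposition of the enolate and loss of the auxiliary compete and conversion falls.
- Fallback: from 3 back to 12, with asymmetric hydrogenation in place of auxiliary alkylation. Aldol condensation of 3 with methyl 2-(benzyloxy)acetate (KOtBu, THF) would give methyl (Z)-2-(benzyloxy)-3-(2,6-dibromo-4-methoxyphenyl)acrylate F2. This is saponified in the same flask (aq. NaOH) to (Z)-2-(benzyloxy)-3-(2,6-dibromo-4-methoxyphenyl)acrylic acid F3. Enantioselective hydrogenation of the C=C bond (H2, Ru(OAc)2(BINAP), using the ligand antipode that leads to the 2S acid, MeOH) would give (S)-2-(benzyloxy)-3-(2,6-dibromo-4-methoxyphenyl)propanoic acid F4. Amide coupling with MeNHOMe·HCl (EDC·HCl, HOBt, iPr2NEt, CH2Cl2) returns to 12. The enantioselectivity with two ortho bromines on the aryl group is itself uncertain, which is why this is the reserve and not the first choice.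

**Step 6.**
- What may go wrong: the aluminium amide may attack the ring carbonyl of the oxazolidinone (endocyclic cleavage) in competition with exocyclic acyl transfer, because the acyl group is α-branched.
- Fallback: from 11 back to 12, by exchange in two stages through an ester. MeOMgBr (MeOH–CH2Cl2, 0 °C) would give methyl (S)-2-(benzyloxy)-3-(2,6-dibromo-4-methoxyphenyl)propanoate F5 and release the auxiliary. MeNHOMe·HCl with iPrMgCl (THF, −20 °C) then converts F5 into 12.

**Step 9.**
- What may go wrong: facial selectivity may be poor if chelation of zinc by the aryl ketone and the benzyl ether is incomplete. Reduction through the open, non-chelated mode gives the syn alcohol, which would end as the 2,3-cis flavan.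
- Fallback: from 16 back to 17, with reagent control instead of substrate control. Corey–Bakshi–Shibata reduction with the (R)-2-methyl-oxazaborolidine catalyst and BH3·SMe2 (toluene, −30 °C) is expected to give the 1R alcohol if ring B acts as the larger group, as is usual for aryl ketones. This fallback makes no new compound (F0).

**Step 12.**
- What may go wrong: slow oxidative addition at the electron-rich C5–Br bond next to the ring fusion would let protodeboronation or β-hydride elimination of the alkylborane and hydrodebromination of the flavan compete.
- Fallback: from 18 and 20, returning at 23. Mizoroki–Heck coupling of 18 with styrene 20 (Pd(OAc)2, P(o-tol)3, K2CO3, DMF, 100 °C) would give (2R,3S)-3-(benzyloxy)-2-[4-(benzyloxy)-3-methoxyphenyl]-5-[(E)-2-(3-(benzyloxy)phenyl)vinyl]-7-methoxychromane F6. The conditions of step 13 (H2, Pd(OH)2/C) would then saturate the C=C bond and cleave the three benzyl ethers in one operation to give 23.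

## Further compounds

F1 | step 10 | lithium alkoxide of the ring A aryne derived from 17 (not isolated) | [Li]O[C@H](c1ccc(OCc2ccccc2)c(OC)c1)[C@@H](OCc1ccccc1)CC1=C(Br)C=C(OC)C#C1
F2 | step 5 | methyl (Z)-2-(benzyloxy)-3-(2,6-dibromo-4-methoxyphenyl)acrylate (not isolated) | COC(=O)/C(OCc1ccccc1)=C/c1c(Br)cc(OC)cc1Br
F3 | step 5 | (Z)-2-(benzyloxy)-3-(2,6-dibromo-4-methoxyphenyl)acrylic acid | OC(=O)/C(OCc1ccccc1)=C/c1c(Br)cc(OC)cc1Br
F4 | step 5 | (S)-2-(benzyloxy)-3-(2,6-dibromo-4-methoxyphenyl)propanoic acid | COc1cc(Br)c(C[C@H](OCc2ccccc2)C(O)=O)c(Br)c1
F5 | step 6 | methyl (S)-2-(benzyloxy)-3-(2,6-dibromo-4-methoxyphenyl)propanoate | COc1cc(Br)c(C[C@H](OCc2ccccc2)C(=O)OC)c(Br)c1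
F0 | step 9 | none | none
F6 | step 12 | (2R,3S)-3-(benzyloxy)-2-[4-(benzyloxy)-3-methoxyphenyl]-5-[(E)-2-(3-(benzyloxy)phenyl)vinyl]-7-methoxychromane | COc1cc(/C=C/c3cccc(OCc4ccccc4)c3)c2c(c1)O[C@H](c1ccc(OCc3ccccc3)c(OC)c1)[C@@H](OCc1ccccc1)C2
A1 | alternative 1 | 2,3-trans-3-(benzyloxy)-2-[4-(benzyloxy)-3-methoxyphenyl]-5-{2-[3-(benzyloxy)phenyl]ethyl}-7-(tert-butyldimethylsilyloxy)-2,3,6,8a-tetrahydro-4H-chromen-4-one (C8a epimers) | CC(C)(C)[Si](C)(C)OC1=CC2O[C@H](c3ccc(OCc4ccccc4)c(OC)c3)[C@@H](OCc3ccccc3)C(=O)C2=C(CCc2cccc(OCc3ccccc3)c2)C1
A2 | alternative 1 | 2-(benzyloxy)-1-[4-(benzyloxy)-3-methoxyphenyl]-7-[3-(benzyloxy)phenyl]-1-{[(E)-3-(tert-butyldimethylsilyloxy)buta-1,3-dienyl]oxy}hept-4-yn-3-one, C1 and C2 arranged as in 17 | C=C(O[Si](C)(C)C(C)(C)C)/C=C/O[C@H](c1ccc(OCc2ccccc2)c(OC)c1)[C@@H](OCc1ccccc1)C(=O)C#CCCc1cccc(OCc2ccccc2)c1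
A3 | alternative 2 | 2,3-trans-5-{2-[3-(benzyloxy)phenyl]ethyl}-2-(4-hydroxy-3-methoxyphenyl)-7-methoxy-3-(4,4,5,5-tetramethyl-1,3,2-dioxaborolan-2-yl)chromane | COc1cc(CCc3cccc(OCc4ccccc4)c3)c2c(c1)O[C@H](c1ccc(O)c(OC)c1)[C@@H](B1OC(C)(C)C(C)(C)O1)C2
A4 | alternative 2 | 3-{2-[3-(benzyloxy)phenyl]ethyl}-2-(hydroxymethyl)-5-methoxyphenol | COc1cc(O)c(CO)c(CCc2cccc(OCc3ccccc3)c2)c1
A5 | alternative 2 | 2-methoxy-4-[(E)-2-(4,4,5,5-tetramethyl-1,3,2-dioxaborolan-2-yl)vinyl]phenol | COc1cc(/C=C/B2OC(C)(C)C(C)(C)O2)ccc1O
A6 | alternative 2 | 5-{2-[3-(benzyloxy)phenyl]ethyl}-3-methoxy-6-methylenecyclohexa-2,4-dien-1-one (o-quinone methide) | C=C1C(=O)C=C(OC)C=C1CCc1cccc(OCc2ccccc2)c1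
A7 | alternative 3 | 2-[4-(benzyloxy)-3-methoxyphenyl]-5-{2-[3-(benzyloxy)phenyl]ethyl}-7-methoxy-2H-chromene, C2 arranged as in 23 | COc1cc(CCc3cccc(OCc4ccccc4)c3)c2c(c1)O[C@H](c1ccc(OCc3ccccc3)c(OC)c1)C=C2
A8 | alternative 3 | 1-{1-[4-(benzyloxy)-3-methoxyphenyl]allyloxy}-3-{2-[3-(benzyloxy)phenyl]ethyl}-5-methoxy-2-vinylbenzene, ether carbon arranged as C2 of 23 | COc1cc(CCc3cccc(OCc4ccccc4)c3)c(C=C)c(c1)O[C@H](c1ccc(OCc3ccccc3)c(OC)c1)C=C
A9 | alternative 3 | 3-{2-[3-(benzyloxy)phenyl]ethyl}-5-methoxy-2-vinylphenol | COc1cc(O)c(C=C)c(CCc2cccc(OCc3ccccc3)c2)c1
A10 | alternative 3 | (E)-3-[4-(benzyloxy)-3-methoxyphenyl]allyl methyl carbonate | COC(=O)OC/C=C/c1ccc(OCc2ccccc2)c(OC)c1
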